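Remark (assumption): locants follow prostanoic acid numbering (C1 = carboxyl carbon, C8–C12 = ring, C9 = ketone, C15 = acetoxy carbon), and mono-tert-butyl azelate 9 is taken as a catalogue compound (otherwise one step from azelaic acid).

## Structural features

The target is a cyclopent-2-en-1-one (ring C8–C12, C9 ketone, C10=C11 alkene) with a saturated 6-carboxyhexyl chain on C8 and an (E)-3-acetoxyoct-1-enyl chain on C12. C8 (R) and C12 (S) are adjacent ring stereocentres with the chains trans. The third stereocentre, C15 (S), lies outside the ring, 1,4 to C12 across the C13=C14 E-alkene, so the ring cannot control it. C8 is α to the ketone and epimerisable (trans is the stable arrangement), whereas C12 is γ to the ketone and doubly allylic, so base removes its proton and moves the ring alkene irreversibly. The C15 allylic acetate does not survive organometallic reagents, hydroxide, Pd(0) or prolonged strong acid, and the C1 acid must be free at the end. The enone sits on the unsubstituted side of the ring and there is no oxygen at C11, so the usual 11-oxygenated intermediates carry a stereocentre that is made only to be destroyed. The real difficulty is the absolute configuration of C12 together with trans C8, set at the C8–C12 bond that joins the two chains, without base-mediated steps on the finished enone. The key step exploits that C9(=O)–C8–C12–C11= is the γ,δ-unsaturated carbonyl array of a Claisen product, with C12 flanked by two alkenes (C10=C11 and C13=C14), and that C1–C9 is azelaic acid.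

## Logic of the disconnections

22 ⇒ 20 (through 21). The acetyl C–O bond on the C15 oxygen is cut. The acetate tolerates none of the organometallic, hydride or amide-base steps, so it goes on last and every earlier intermediate carries a robust silyl ether instead. The forward step must acylate a secondary allylic alcohol beside a free C1 acid without deprotonating C12.

20 ⇒ 19 ⇒ 18. The O15–Si bond and then the C1 ester O–C(CH3)3 bond are cut. This keeps C1 distinct from the C9 carboxyl that is used earlier, and keeps O15 masked while acid is applied. The forward demand is an ester cleavage that leaves the allylic silyl ether and the enone alone, followed by a non-basic desilylation.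

18 ⇒ 17. The C10=C11 ring bond is cut (ring-closing metathesis transform), opening the ring to an acyclic ketone with a vinyl group on C9 and an E-propenyl group on C12. The ring stereochemistry becomes an acyclic vicinal pair, and the enone appears in its final position without any elimination. The catalyst must load on the propenyl group and not on the C13=C14 alkene.

17 ⇒ 15 ⇒ 13. The C9–C10 bond is cut to a vinyl nucleophile and an N-methoxy-N-methylamide, which goes back to the C9 acid. The forward demand is mono-addition without attack on the C1 ester and without loss of C8.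

13 ⇒ 10 (through 12 and 11). This is the key cut: the C8–C12 bond is broken and the C9–O–C(carbinol) ester link is restored, a [3,3] transform. In one sentence, the route is a sigmatropic rearrangement of the silyl ketene acetal of 10. Two adjacent stereocentres, the bond joining the two chains and the E-propenyl handle are traced to one purchased carbinol stereocentre and one E-alkene. The molecule falls into a C9 diacid half-ester and a dienol. The forward step needs a chair transition state, a defined ketene acetal geometry and tolerance of the second ester.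

10 ⇒ 8 + 9. The ester C9(=O)–O bond is cut. This is the convergent point; the forward acylation must not ionise the dienylic alcohol.

8 ⇒ 6 ⇒ 4 + 5. The C11=C12 alkene is traced to an alkyne, and the C12–C13 sp–sp2 bond is cut. The two stereocentres then come from two purchased propargylic alcohols; the forward demand is a trans-selective, hydroxyl-directed alkyne reduction and a geometry-retaining coupling.

4 ⇒ 2 ⇒ 1. The C13–I bond (alkyne hydrometalation then iodination) and the O15–Si bond are cut, reaching the purchased C15 stereocentre.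

## Other disconnections considered

Alternative 1: (first to mind) Re-introduce an oxygen at C11 and cut C12–C13 by a conjugate-addition transform. Forward, copper-mediated 1,4-addition of the alkenyl unit of 4 (after iodine–metal exchange) to the 4-silyloxy enone A1 would give the protected 11-oxy ketone A2, trans to the C11 substituent. β-Elimination of the C11 oxygen would then give the C10=C11 enone. A1 needs its own enantioselective synthesis, and its stereocentre exists only to be eliminated. The elimination is an acid- or base-mediated step on a ketone whose C12–H is about to become γ-acidic, which is where double-bond migration is expected. The chosen plan never carries a C11 oxygen and sets C8 and C12 in one event.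

Alternative 2: Cut C11–C12 by a 4π-electrocyclisation transform. Forward, a Lewis-acid-promoted silicon-directed Nazarov cyclisation of the β-silyl trienone A3 would close the ring, and loss of silicon would place the alkene at C10=C11. This addresses the unusual enone position directly. However, the conrotation sense that fixes C12 would be governed only by the remote C15 centre, so C12 is essentially uncontrolled. The C13=C14 alkene also extends the cation and sits next to an ionisable allylic silyloxy group under Lewis acid, and C8 would be set only by protonation.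

Alternative 3: Cut both C12–C13 and C7–C8 on the parent enone. Forward, a catalytic enantioselective 1,4-addition of the alkenyl unit of 4 to cyclopent-2-en-1-one A4, with trapping of the enolate by the iodo ester A5, would give the 11-deoxy ketone A6. A kinetic silyl enol ether at C10 and a Saegusa–Ito oxidation would then introduce C10=C11. Alkylation of a cyclopentanone enolate with an unactivated primary iodide competes with proton transfer, so the α-chain would probably need an indirect installation. A chiral catalyst acting on a chiral nucleophile raises a matched/mismatched question, and the late Pd(II) oxidation must distinguish C10 from C8 next to an allylic system. That is two stereocontrolling events and a late oxidation against one event in the chosen plan.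

Key step: step 6

## Steps

Step 1
Reactants: 1 (S)-oct-1-yn-3-ol
Product: 2 (S)-tert-butyl(oct-1-yn-3-yloxy)diphenylsilane
Conditions: TBDPSCl, imidazole, DMF, rt
Reagents that add atoms: tert-butyl(chloro)diphenylsilane, CC(C)(C)[Si](Cl)(c1ccccc1)c1ccccc1
Why: Imidazole-promoted silylation of a secondary propargylic alcohol; C15 is not touched. TBDPS is chosen because it should survive hydride, amide base, Grignard reagent and trifluoroacetic acid later.

Step 2
Reactants: 2 (S)-tert-butyl(oct-1-yn-3-yloxy)diphenylsilane
Product: 4 tert-butyl{[(1E,3S)-1-iodooct-1-en-3-yl]oxy}diphenylsilane, via alkenylzirconocene chloride 3 (not isolated)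
Conditions: Cp2Zr(H)Cl, THF, rt; then I2, THF, 0 °C
Reagents that add atoms: iodine, II
Why: Hydrozirconation (syn addition, Zr on the terminal carbon) followed by iodinolysis with retention should give only the E-iodoalkene.

Step 3
Reactants: 4 tert-butyl{[(1E,3S)-1-iodooct-1-en-3-yl]oxy}diphenylsilane; 5 (R)-but-3-yn-2-ol
Product: 6 (2R,5E,7S)-7-[(tert-butyldiphenylsilyl)oxy]dodec-5-en-3-yn-2-ol
Conditions: Pd(PPh3)2Cl2 (cat.), CuI (cat.), Et3N, THF, rt
Reagents that add atoms: none
Why: Sonogashira coupling of an alkenyl iodide with a terminal alkyne, with retention of the E geometry; the free propargylic alcohol is tolerated and both stereocentres are spectators.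

Step 4
Reactants: 6 (2R,5E,7S)-7-[(tert-butyldiphenylsilyl)oxy]dodec-5-en-3-yn-2-ol
Product: 8 (2R,3E,5E,7S)-7-[(tert-butyldiphenylsilyl)oxy]dodeca-3,5-dien-2-ol, via cyclic alkenylaluminate 7 (not isolated)
Conditions: Red-Al, THF, 0 °C to rt; aq. Rochelle salt
Reagents that add atoms: none
Why: Hydroxyl-directed trans-hydroalumination of a propargylic alcohol (hydride to C3, aluminium on C4, held in a five-membered aluminate) and protonolysis with retention should give the E-alkene. Only the alkyne next to the free OH is reduced.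

Step 5
Reactants: 8 (2R,3E,5E,7S)-7-[(tert-butyldiphenylsilyl)oxy]dodeca-3,5-dien-2-ol; 9 9-tert-butoxy-9-oxononanoic acid
Product: 10 1-tert-butyl 9-[(2R,3E,5E,7S)-7-[(tert-butyldiphenylsilyl)oxy]dodeca-3,5-dien-2-yl] nonanedioate
Conditions: DCC, DMAP (cat.), CH2Cl2, 0 °C to rt
Reagents that add atoms: none
Why: Steglich esterification; the carbinol C–O bond is not broken, so the R configuration is kept, and the neutral conditions avoid ionisation of the dienylic alcohol.

Step 6
Reactants: 10 1-tert-butyl 9-[(2R,3E,5E,7S)-7-[(tert-butyldiphenylsilyl)oxy]dodeca-3,5-dien-2-yl] nonanedioate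
Product: 13 (2R)-9-tert-butoxy-2-[(2E,4R,5E,7S)-7-[(tert-butyldiphenylsilyl)oxy]dodeca-2,5-dien-4-yl]-9-oxononanoic acid, via bis(trimethylsilyl) ketene acetal 11 (not isolated), via rearranged trimethylsilyl ester 12 (not isolated)
Conditions: LDA (2.4 equiv), THF/DMPU (3:1), −78 °C; Me3SiCl (3 equiv); −78 °C to rt, then 40 °C; 1 M HCl/THF, 0 °C
Reagents that add atoms: none
Why: This is an Ireland–Claisen rearrangement; the closest known type is the rearrangement of secondary (E)-allylic esters with 1,3-chirality transfer. Excess LDA deprotonates both ester α-positions; in the DMPU medium the allylic ester should give the Z(O)-enolate through an open transition state, and O-silylation fixes it as ketene acetal 11 with the C7 chain cis to OSiMe3. On warming, 11 undergoes the suprafacial [3,3] shift through a chair with the carbinol methyl group equatorial, forming the C8–C12 bond, the C9 carboxyl (as silyl ester 12) and the new E-propenyl alkene; the six-atom array exists only at the proximal C11=C12 alkene, so C13=C14 and C15 are spectators, and the tert-butyl ketene acetal, which has no allyl group, reverts to the ester on acidic work-up. No ring is closed. C12 is controlled by the purchased (R)-carbinol centre: with methyl equatorial and the E-C11=C12 geometry the ketene acetal can reach only one face of C12, which gives the 12S arrangement of the target while the C–O stereocentre is destroyed. C8 is controlled by ketene acetal geometry: the C7 chain, trans to the allylic oxygen and therefore equatorial, next to the equatorial C13 substituent gives the 8R,12S pair that becomes trans on the ring. The selectivities needed are chair over boat (secured by the acyclic substrate), equatorial over axial methyl (secured by 1,3-diaxial strain in the alternative chair) and Z(O)- over E(O)-enolate (secured by DMPU); discrimination between the two esters is not needed because only one ketene acetal can rearrange. C8 is α to the future ring ketone, so an error there is correctable, whereas C12 depends only on the robust elements.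

Step 7
Reactants: 13 (2R)-9-tert-butoxy-2-[(2E,4R,5E,7S)-7-[(tert-butyldiphenylsilyl)oxy]dodeca-2,5-dien-4-yl]-9-oxononanoic acid
Product: 15 tert-butyl (8R)-8-[(2E,4R,5E,7S)-7-[(tert-butyldiphenylsilyl)oxy]dodeca-2,5-dien-4-yl]-9-[methoxy(methyl)amino]-9-oxononanoate, via acid chloride 14 (not isolated)
Conditions: 1-chloro-N,N,2-trimethylprop-1-en-1-amine, CH2Cl2, 0 °C to rt; then MeNH(OMe)·HCl, pyridine, 0 °C to rt
Reagents that add atoms: N,O-dimethylhydroxylamine hydrochloride, CNOC.Cl
Why: The Ghosez reagent makes the acid chloride of a hindered α-branched acid under neutral conditions, so the tert-butyl ester and silyl ether should survive, and amidation then gives the Weinreb amide. Pyridine rather than a trialkylamine keeps ketene formation, and with it C8 epimerisation, down.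

Step 8
Reactants: 15 tert-butyl (8R)-8-[(2E,4R,5E,7S)-7-[(tert-butyldiphenylsilyl)oxy]dodeca-2,5-dien-4-yl]-9-[methoxy(methyl)amino]-9-oxononanoate
Product: 17 tert-butyl (8R)-8-[(2E,4R,5E,7S)-7-[(tert-butyldiphenylsilyl)oxy]dodeca-2,5-dien-4-yl]-9-oxoundec-10-enoate, via magnesium hemiaminal adduct 16 (not isolated)
Conditions: CH2=CHMgBr, THF, −78 to 0 °C; inverse quench into cold 1 M HCl
Reagents that add atoms: vinylmagnesium bromide, C=C[Mg]Br
Why: Nahm–Weinreb ketone synthesis; the chelated adduct 16 holds the ketone oxidation level until the quench, and the tert-butyl ester is inert at this temperature. The acidic inverse quench protonates the liberated amine before it can add to the vinyl ketone.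

Step 9
Reactants: 17 tert-butyl (8R)-8-[(2E,4R,5E,7S)-7-[(tert-butyldiphenylsilyl)oxy]dodeca-2,5-dien-4-yl]-9-oxoundec-10-enoate
Product: 18 tert-butyl 7-[(1R,2S)-2-[(1E,3S)-3-[(tert-butyldiphenylsilyl)oxy]oct-1-en-1-yl]-5-oxocyclopent-3-en-1-yl]heptanoate
Conditions: Hoveyda–Grubbs II (5 mol %), CH2Cl2 (5 mM), 40 °C
Reagents that add atoms: none
Why: Ring-closing metathesis of a 1,6-dien-3-one to a cyclopent-2-enone. The carbene should load on the methyl-terminated propenyl group rather than on the electron-poor enone or the C13=C14 alkene, which is flanked by C12 and the bulky silyloxy carbon, and then close the five-membered ring. The former carbinol carbon leaves as propene, and C8 and C12 are untouched.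

Step 10
Reactants: 18 tert-butyl 7-[(1R,2S)-2-[(1E,3S)-3-[(tert-butyldiphenylsilyl)oxy]oct-1-en-1-yl]-5-oxocyclopent-3-en-1-yl]heptanoate
Product: 19 7-[(1R,2S)-2-[(1E,3S)-3-[(tert-butyldiphenylsilyl)oxy]oct-1-en-1-yl]-5-oxocyclopent-3-en-1-yl]heptanoic acid
Conditions: CF3CO2H/CH2Cl2 (1:4), 0 °C to rt; toluene azeotrope
Reagents that add atoms: none
Why: Acidolysis of the tert-butyl ester (loss of isobutene). The TBDPS ether is the acid-stable silyl group and the cross-conjugated enone is acid-tolerant; no base is used, so C12 is safe.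

Step 11
Reactants: 19 7-[(1R,2S)-2-[(1E,3S)-3-[(tert-butyldiphenylsilyl)oxy]oct-1-en-1-yl]-5-oxocyclopent-3-en-1-yl]heptanoic acid
Product: 20 7-[(1R,2S)-2-[(1E,3S)-3-hydroxyoct-1-en-1-yl]-5-oxocyclopent-3-en-1-yl]heptanoic acid (prostaglandin A1)
Conditions: HF·pyridine, THF/pyridine, 0 °C to rt
Reagents that add atoms: none
Why: Fluoride-mediated Si–O cleavage under buffered, non-basic conditions; the C15–O bond is not broken, so the S configuration is kept.

Step 12
Reactants: 20 7-[(1R,2S)-2-[(1E,3S)-3-hydroxyoct-1-en-1-yl]-5-oxocyclopent-3-en-1-yl]heptanoic acid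
Product: 22 7-[(1R,2S)-2-[(1E,3S)-3-acetoxyoct-1-en-1-yl]-5-oxocyclopent-3-en-1-yl]heptanoic acid, via mixed acetic anhydride 21 (not isolated)
Conditions: Ac2O (10 equiv), pyridine, CH2Cl2, 0 °C to rt; then H2O/THF, rt
Reagents that add atoms: acetic anhydride, CC(=O)OC(C)=O; water, O (hydrolysis of 21)
Why: Pyridine-mediated O-acetylation of the secondary allylic alcohol with retention (acyl–O bond formation). The C1 acid is acylated reversibly to 21, which the aqueous stir returns to the acid. Pyridine is too weak a base to deprotonate C12, and the large excess of anhydride keeps intermolecular ester formation down.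

## Compound list

1 | (S)-oct-1-yn-3-ol | CCCCC[C@H](O)C#C | starting material
2 | (S)-tert-butyl(oct-1-yn-3-yloxy)diphenylsilane | CCCCC[C@H](O[Si](c1ccccc1)(c1ccccc1)C(C)(C)C)C#C | intermediate
3 | chlorido[(1E,3S)-3-(tert-butyldiphenylsilyloxy)oct-1-en-1-yl]zirconocene (Cp drawn σ-bonded) | CCCCC[C@H](O[Si](c1ccccc1)(c1ccccc1)C(C)(C)C)/C=C/[Zr](Cl)(C1C=CC=C1)C1C=CC=C1 | intermediate (not isolated)
4 | tert-butyl{[(1E,3S)-1-iodooct-1-en-3-yl]oxy}diphenylsilane | CCCCC[C@H](O[Si](c1ccccc1)(c1ccccc1)C(C)(C)C)/C=C/I | intermediate
5 | (R)-but-3-yn-2-ol | C[C@@H](O)C#C | starting material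
6 | (2R,5E,7S)-7-[(tert-butyldiphenylsilyl)oxy]dodec-5-en-3-yn-2-ol | C[C@@H](O)C#C/C=C/[C@H](CCCCC)O[Si](c1ccccc1)(c1ccccc1)C(C)(C)C | intermediate
7 | sodium cyclic alkoxy(alkenyl)bis(2-methoxyethoxy)aluminate from trans-hydroalumination of 6 (Al on C4, H on C3; schematic) | C[C@H]1O[Al-](OCCOC)(OCCOC)C(/C=C/[C@H](CCCCC)O[Si](c2ccccc2)(c2ccccc2)C(C)(C)C)=C1.[Na+] | intermediate (not isolated)
8 | (2R,3E,5E,7S)-7-[(tert-butyldiphenylsilyl)oxy]dodeca-3,5-dien-2-ol | C[C@@H](O)/C=C/C=C/[C@H](CCCCC)O[Si](c1ccccc1)(c1ccccc1)C(C)(C)C | intermediate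
9 | 9-tert-butoxy-9-oxononanoic acid (mono-tert-butyl azelate) | OC(=O)CCCCCCCC(=O)OC(C)(C)C | starting material
10 | 1-tert-butyl 9-[(2R,3E,5E,7S)-7-[(tert-butyldiphenylsilyl)oxy]dodeca-3,5-dien-2-yl] nonanedioate | C[C@@H](OC(=O)CCCCCCCC(=O)OC(C)(C)C)/C=C/C=C/[C@H](CCCCC)O[Si](c1ccccc1)(c1ccccc1)C(C)(C)C | intermediate
11 | bis(trimethylsilyl) ketene acetal of 10 (allylic terminus Z, C7 chain cis to OSiMe3; tert-butyl terminus geometry immaterial) | C[C@@H](O/C(O[Si](C)(C)C)=C/CCCCCC=C(O[Si](C)(C)C)OC(C)(C)C)/C=C/C=C/[C@H](CCCCC)O[Si](c1ccccc1)(c1ccccc1)C(C)(C)C | intermediate (not isolated)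
12 | trimethylsilyl ester of 13 still carrying the tert-butyl trimethylsilyl ketene acetal at C1–C2 | CCCCC[C@@H](/C=C/[C@@H](/C=C/C)[C@@H](CCCCCC=C(O[Si](C)(C)C)OC(C)(C)C)C(=O)O[Si](C)(C)C)O[Si](c1ccccc1)(c1ccccc1)C(C)(C)C | intermediate (not isolated)
13 | (2R)-9-tert-butoxy-2-[(2E,4R,5E,7S)-7-[(tert-butyldiphenylsilyl)oxy]dodeca-2,5-dien-4-yl]-9-oxononanoic acid | CCCCC[C@@H](/C=C/[C@@H](/C=C/C)[C@@H](CCCCCCC(=O)OC(C)(C)C)C(=O)O)O[Si](c1ccccc1)(c1ccccc1)C(C)(C)C | intermediate
14 | tert-butyl (8R)-9-chloro-8-[(2E,4R,5E,7S)-7-[(tert-butyldiphenylsilyl)oxy]dodeca-2,5-dien-4-yl]-9-oxononanoate (acid chloride of 13) | CCCCC[C@@H](/C=C/[C@@H](/C=C/C)[C@@H](CCCCCCC(=O)OC(C)(C)C)C(=O)Cl)O[Si](c1ccccc1)(c1ccccc1)C(C)(C)C | intermediate (not isolated)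
15 | tert-butyl (8R)-8-[(2E,4R,5E,7S)-7-[(tert-butyldiphenylsilyl)oxy]dodeca-2,5-dien-4-yl]-9-[methoxy(methyl)amino]-9-oxononanoate | CCCCC[C@@H](/C=C/[C@@H](/C=C/C)[C@@H](CCCCCCC(=O)OC(C)(C)C)C(=O)N(C)OC)O[Si](c1ccccc1)(c1ccccc1)C(C)(C)C | intermediate
16 | bromomagnesium alkoxide of the vinyl adduct of 15 (tetrahedral C9, configuration at C9 undefined) | CCCCC[C@@H](/C=C/[C@@H](/C=C/C)[C@@H](CCCCCCC(=O)OC(C)(C)C)C(O[Mg]Br)(C=C)N(C)OC)O[Si](c1ccccc1)(c1ccccc1)C(C)(C)C | intermediate (not isolated)
17 | tert-butyl (8R)-8-[(2E,4R,5E,7S)-7-[(tert-butyldiphenylsilyl)oxy]dodeca-2,5-dien-4-yl]-9-oxoundec-10-enoate | CCCCC[C@@H](/C=C/[C@@H](/C=C/C)[C@@H](CCCCCCC(=O)OC(C)(C)C)C(=O)C=C)O[Si](c1ccccc1)(c1ccccc1)C(C)(C)C | intermediate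
18 | tert-butyl 7-[(1R,2S)-2-[(1E,3S)-3-[(tert-butyldiphenylsilyl)oxy]oct-1-en-1-yl]-5-oxocyclopent-3-en-1-yl]heptanoate | CCCCC[C@@H](/C=C/[C@H]1C=CC(=O)[C@@H]1CCCCCCC(=O)OC(C)(C)C)O[Si](c1ccccc1)(c1ccccc1)C(C)(C)C | intermediate
19 | 7-[(1R,2S)-2-[(1E,3S)-3-[(tert-butyldiphenylsilyl)oxy]oct-1-en-1-yl]-5-oxocyclopent-3-en-1-yl]heptanoic acid | CCCCC[C@@H](/C=C/[C@H]1C=CC(=O)[C@@H]1CCCCCCC(=O)O)O[Si](c1ccccc1)(c1ccccc1)C(C)(C)C | intermediate
20 | 7-[(1R,2S)-2-[(1E,3S)-3-hydroxyoct-1-en-1-yl]-5-oxocyclopent-3-en-1-yl]heptanoic acid (prostaglandin A1) | CCCCC[C@H](O)/C=C/[C@H]1C=CC(=O)[C@@H]1CCCCCCC(=O)O | intermediate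
21 | mixed anhydride of 22 with acetic acid at C1 | CCCCC[C@@H](/C=C/[C@H]1C=CC(=O)[C@@H]1CCCCCCC(=O)OC(C)=O)OC(C)=O | intermediate (not isolated)
22 | 7-[(1R,2S)-2-[(1E,3S)-3-acetoxyoct-1-en-1-yl]-5-oxocyclopent-3-en-1-yl]heptanoic acid (CNP0281518.1) | CCCCC[C@@H](/C=C/[C@H]1C=CC(=O)[C@@H]1CCCCCCC(=O)O)OC(C)=O | target

## Step count and least certain steps

Total: 12 steps. Longest linear sequence: 12 steps (1 to 22); 5 and 9 enter as purchased compounds.

Step 6 (key step). The most likely failure is erosion of enolate geometry when two esters are enolised at once, which would lower the simple diastereoselection at C8; condensation between the two ester termini before silylation is a second risk. C12 should be unaffected, since it depends only on the chair and on the E-alkene. The fallback sets out from 10 and returns at 18. The rearrangement is run without insisting on enolate geometry, and the C8-epimeric acid F1 that accompanies 13 is carried with it through steps 7–9. It passes through the acid chloride F2, the Weinreb amide F3, the magnesium adduct F4 and the vinyl ketone F5 to the cis-cyclopentenone F6. Brief treatment of the 18/F6 mixture with a mild amine base (Et3N, CH2Cl2, rt) should then epimerise C8, which is α to the ketone, to the thermodynamically preferred trans isomer 18. This replaces kinetic control of C8 in the sigmatropic step by thermodynamic control on the ring.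

Step 9. The carbene may load slowly on a 1,2-disubstituted alkene next to a tertiary carbon. Oligomerisation through the enone, engagement of the C13=C14 alkene (ring closure the wrong way, with loss of the ω-chain) or ruthenium hydride migration of the skipped diene could then compete. The fallback sets out from 17 and returns at 18. Luche reduction (NaBH4, CeCl3, MeOH, −78 °C) gives the C9 allylic alcohol F7 as an epimer mixture. Ring-closing metathesis of this electron-rich vinyl carbinol gives the cyclopentenol F8, and allylic oxidation (MnO2, CH2Cl2) gives 18. The ring is thus closed at the alcohol oxidation level.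

Step 8. Conjugate addition of the liberated N-methoxy-N-methylamine or of excess Grignard reagent to the new vinyl ketone, attack on the tert-butyl ester, or enolisation at C8 may reduce the return. The fallback sets out from 13 and returns at 17. The acid chloride 14, generated as in step 7, is coupled directly with tributyl(vinyl)stannane under palladium catalysis (Stille acylation), which avoids both the amide and the Grignard reagent.

Step 4. Hydroalumination of a conjugated enyne may be incompletely regioselective (1,4-reduction, allene formation or over-reduction), and the alkoxide may attack the silyl ether. The fallback sets out from 4 and returns at 8. A Heck reaction of 4 with but-3-en-2-one (Pd(OAc)2, Bu4NCl, NaHCO3, DMF) gives the E,E-dienone F9, and a Corey–Bakshi–Shibata reduction with the (S)-oxazaborolidine and BH3·SMe2 sets the R carbinol of 8 by catalyst control.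

Step 10. Partial loss of the allylic silyl ether in acid, followed by ionisation at C15 (epimerisation or allylic transposition), is the main risk. The fallback sets out from 18 and returns at 22, and changes the order of unmasking. HF·pyridine first gives the hydroxy ester F10, acetylation (Ac2O, pyridine) gives the acetoxy ester F11, and the tert-butyl ester is cleaved last (CF3CO2H/CH2Cl2 at 0 °C, or ZnBr2 in CH2Cl2). The acid then meets only the less ionisable acetate and never a free or silylated allylic alcohol.

## Further compounds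

F1 | step 6 | (2S)-9-tert-butoxy-2-[(2E,4R,5E,7S)-7-[(tert-butyldiphenylsilyl)oxy]dodeca-2,5-dien-4-yl]-9-oxononanoic acid (C8 epimer of 13) | CCCCC[C@@H](/C=C/[C@@H](/C=C/C)[C@H](CCCCCCC(=O)OC(C)(C)C)C(=O)O)O[Si](c1ccccc1)(c1ccccc1)C(C)(C)C
F2 | step 6 | acid chloride of F1 (C8 epimer of 14) | CCCCC[C@@H](/C=C/[C@@H](/C=C/C)[C@H](CCCCCCC(=O)OC(C)(C)C)C(=O)Cl)O[Si](c1ccccc1)(c1ccccc1)C(C)(C)C
F3 | step 6 | N-methoxy-N-methylamide of F1 (C8 epimer of 15) | CCCCC[C@@H](/C=C/[C@@H](/C=C/C)[C@H](CCCCCCC(=O)OC(C)(C)C)C(=O)N(C)OC)O[Si](c1ccccc1)(c1ccccc1)C(C)(C)C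
F4 | step 6 | bromomagnesium alkoxide of the vinyl adduct of F3 (C8 epimer of 16) | CCCCC[C@@H](/C=C/[C@@H](/C=C/C)[C@H](CCCCCCC(=O)OC(C)(C)C)C(O[Mg]Br)(C=C)N(C)OC)O[Si](c1ccccc1)(c1ccccc1)C(C)(C)C
F5 | step 6 | tert-butyl (8S)-8-[(2E,4R,5E,7S)-7-[(tert-butyldiphenylsilyl)oxy]dodeca-2,5-dien-4-yl]-9-oxoundec-10-enoate (C8 epimer of 17) | CCCCC[C@@H](/C=C/[C@@H](/C=C/C)[C@H](CCCCCCC(=O)OC(C)(C)C)C(=O)C=C)O[Si](c1ccccc1)(c1ccccc1)C(C)(C)C
F6 | step 6 | tert-butyl 7-[(1S,2S)-2-[(1E,3S)-3-[(tert-butyldiphenylsilyl)oxy]oct-1-en-1-yl]-5-oxocyclopent-3-en-1-yl]heptanoate (cis, C8 epimer of 18) | CCCCC[C@@H](/C=C/[C@H]1C=CC(=O)[C@H]1CCCCCCC(=O)OC(C)(C)C)O[Si](c1ccccc1)(c1ccccc1)C(C)(C)C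
F7 | step 9 | tert-butyl (8R)-8-[(2E,4R,5E,7S)-7-[(tert-butyldiphenylsilyl)oxy]dodeca-2,5-dien-4-yl]-9-hydroxyundec-10-enoate (C9 epimers) | CCCCC[C@@H](/C=C/[C@@H](/C=C/C)[C@@H](CCCCCCC(=O)OC(C)(C)C)C(O)C=C)O[Si](c1ccccc1)(c1ccccc1)C(C)(C)C
F8 | step 9 | 9-hydroxy analogue of 18 (cyclopent-3-en-1-ol in place of the enone, C9 epimers, C8 and C12 as in 18) | CCCCC[C@@H](/C=C/[C@H]1C=CC(O)[C@@H]1CCCCCCC(=O)OC(C)(C)C)O[Si](c1ccccc1)(c1ccccc1)C(C)(C)C
F0 | step 8 | none | none
F9 | step 4 | (3E,5E,7S)-7-[(tert-butyldiphenylsilyl)oxy]dodeca-3,5-dien-2-one | CC(=O)/C=C/C=C/[C@H](CCCCC)O[Si](c1ccccc1)(c1ccccc1)C(C)(C)C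
F10 | step 10 | tert-butyl 7-[(1R,2S)-2-[(1E,3S)-3-hydroxyoct-1-en-1-yl]-5-oxocyclopent-3-en-1-yl]heptanoate | CCCCC[C@H](O)/C=C/[C@H]1C=CC(=O)[C@@H]1CCCCCCC(=O)OC(C)(C)C
F11 | step 10 | tert-butyl 7-[(1R,2S)-2-[(1E,3S)-3-acetoxyoct-1-en-1-yl]-5-oxocyclopent-3-en-1-yl]heptanoate | CCCCC[C@@H](/C=C/[C@H]1C=CC(=O)[C@@H]1CCCCCCC(=O)OC(C)(C)C)OC(C)=O
A1 | alternative 1 | tert-butyl 7-[(3R)-3-[(tert-butyldimethylsilyl)oxy]-5-oxocyclopent-1-en-1-yl]heptanoate | O=C1C[C@@H](O[Si](C)(C)C(C)(C)C)C=C1CCCCCCC(=O)OC(C)(C)C
A2 | alternative 1 | tert-butyl 7-[(1R,2R,3R)-3-[(tert-butyldimethylsilyl)oxy]-2-[(1E,3S)-3-[(tert-butyldiphenylsilyl)oxy]oct-1-en-1-yl]-5-oxocyclopentyl]heptanoate | CCCCC[C@@H](/C=C/[C@H]1[C@H](O[Si](C)(C)C(C)(C)C)CC(=O)[C@@H]1CCCCCCC(=O)OC(C)(C)C)O[Si](c1ccccc1)(c1ccccc1)C(C)(C)C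
A3 | alternative 2 | tert-butyl (8E,10E,12S)-12-[(tert-butyldiphenylsilyl)oxy]-8-[(2E)-3-(trimethylsilyl)prop-2-enoyl]heptadeca-8,10-dienoate | C[Si](C)(C)/C=C/C(=O)/C(CCCCCCC(=O)OC(C)(C)C)=C/C=C/[C@H](CCCCC)O[Si](c1ccccc1)(c1ccccc1)C(C)(C)C
A4 | alternative 3 | cyclopent-2-en-1-one | O=C1C=CCC1
A5 | alternative 3 | tert-butyl 7-iodoheptanoate | ICCCCCCC(=O)OC(C)(C)C
A6 | alternative 3 | tert-butyl 7-[(1R,2R)-2-[(1E,3S)-3-[(tert-butyldiphenylsilyl)oxy]oct-1-en-1-yl]-5-oxocyclopentyl]heptanoate | CCCCC[C@@H](/C=C/[C@H]1CCC(=O)[C@@H]1CCCCCCC(=O)OC(C)(C)C)O[Si](c1ccccc1)(c1ccccc1)C(C)(C)C
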